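A direct plan would etherify 4-bromo-2,6-dimethoxyphenol A1 with rac-2-bromopropanoic acid A2 to give rac-2-(4-bromo-2,6-dimethoxyphenoxy)propanoic acid A3, would add the decarboxylated α-aryloxyethyl unit of A3 to 3,4,5-trimethoxybenzaldehyde A4 under dual photoredox/chromium catalysis to give the threo bromo alcohol A5, and would finish by Suzuki coupling of A5 with the (E)-hydroxypropenyl pinacol boronate A6.
Its weakest step would be the decarboxylative chromium-mediated carbonyl addition of A3 to A4: it would have to form the C7–C8 bond and fix both the absolute and the threo configuration in a reaction class with no precedent for α-aryloxyalkyl chromium nucleophiles, while an aryl bromide sits under strongly reducing conditions.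
Second would be the aqueous etherification of the doubly ortho-substituted phenoxide of A1 with the secondary α-bromo carboxylate of A2: a hindered SN2 that competes with hydrolysis, and it builds a stereocentre and a carboxyl carbon that the next step destroys.
Third would be the closing Suzuki coupling of A5 with A6: it attaches, on the fully stereodefined material, a three-carbon chain that a commercial monolignol already carries, and an unprotected alkenyl boronate is prone to protodeboronation.

**Retrosynthetic overview**
Feature used: in the ketone oxidation state, C8–H lies between the C7 carbonyl and the ring-B ether oxygen O4', so C8 epimerises with base while C7 is prochiral.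
Key disconnection: C7–H, with C8 set dynamically; asymmetric hydrogenation of racemic ketone 5 under dynamic kinetic resolution should create both stereocentres in the last step.
Ketone 5 comes from SN2 etherification (C8–O4') of racemic α-bromo ketone 2 with intact (E)-sinapyl alcohol 3, which brings ring B and the complete C7'–C9' chain; 2 comes from bromination of propiophenone 1.
No ring is formed: rings A and B are bought as arenes and are never modified.
The design needs no C7–C8 bond construction, makes no stereocentre that is later erased, and has no late cross-coupling.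

Key step: step 3

Remark: neolignan locants are used (C7 carbinol carbon, C8 ether-bearing carbon, C9 methyl, primed locants on ring B); (E)-sinapyl alcohol 3 is taken as a commercial monolignol, chromatographed before use.
Abbreviations: xylbinap = 2,2'-bis[bis(3,5-dimethylphenyl)phosphino]-1,1'-binaphthyl; daipen = 1,1-bis(4-methoxyphenyl)-3-methylbutane-1,2-diamine.

Step 1
Reactants: 1 1-(3,4,5-trimethoxyphenyl)propan-1-one
Product: 2 rac-2-bromo-1-(3,4,5-trimethoxyphenyl)propan-1-one
Conditions: CuBr2 (2.1 equiv), EtOAc–CHCl3 1:1, reflux, 4 h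
Reagents that add atoms: CuBr2 (copper dibromide), [Cu+2].[Br-].[Br-]
Why: α-Bromination of an enolisable aryl ketone by copper dibromide through its enol, which should be selective for C8 over the electron-rich but acyl-deactivated ring A and should stop at the monobromide; racemic C8 is intended.

Step 2
Reactants: 2 rac-2-bromo-1-(3,4,5-trimethoxyphenyl)propan-1-one; 3 (E)-sinapyl alcohol (1.05 equiv)
Product: 5 rac-2-{4-[(1E)-3-hydroxyprop-1-en-1-yl]-2,6-dimethoxyphenoxy}-1-(3,4,5-trimethoxyphenyl)propan-1-one, via potassium phenoxide 4 (not isolated)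
Conditions: K2CO3 (1.5 equiv), acetone, N2, 45 °C, 12 h
Reagents that add atoms: none
Why: Williamson etherification (SN2 of phenoxide 4 at the carbonyl-activated secondary bromide), in which carbonate deprotonates the phenol but not the allylic alcohol so that only O4' is alkylated; C8 is left racemic because step 3 resolves it dynamically.

Step 3
Reactants: 5 rac-2-{4-[(1E)-3-hydroxyprop-1-en-1-yl]-2,6-dimethoxyphenoxy}-1-(3,4,5-trimethoxyphenyl)propan-1-one
Product: 7 (1R,2R)-2-{4-[(1E)-3-hydroxyprop-1-en-1-yl]-2,6-dimethoxyphenoxy}-1-(3,4,5-trimethoxyphenyl)propan-1-ol, via potassium enolate 6 (not isolated)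
Conditions: trans-RuCl2[(R)-xylbinap][(R)-daipen] (1 mol %), t-BuOK (0.3 equiv), H2 (10 atm), i-PrOH, 25 °C, 24 h
Reagents that add atoms: none
Why: Noyori-type bifunctional hydrogenation, in which the RuH2(diphosphine)(diamine) species formed from precatalyst, base and H2 transfers Ru–H to C7 and N–H to the carbonyl oxygen through a six-membered outer-sphere transition state without binding the substrate to the metal. The closest known reaction type is the asymmetric hydrogenation under dynamic kinetic resolution of racemic α-aryloxy, α-alkoxy and α-amido ketones with RuCl2(diphosphine)(diamine)/t-BuOK, together with the transfer hydrogenation of racemic benzoin to threo-hydrobenzoin; no ring is closed. C7 is set by the catalyst, whose (R)-xylbinap/(R)-daipen pocket distinguishes ring A from the C8 branch and should deliver hydride to the Si face of the carbonyl (7R). C8 is set by dynamic kinetic resolution: t-BuOK interconverts the ketone enantiomers through planar enolate 6 faster than either is reduced, and only the (8R)-ketone can meet that face in a Felkin–Anh arrangement (hydride anti to the C8–O4' bond, passing C8–H, C9 methyl inside), so the racemate should be funnelled to the threo (7R,8R) alcohol. The step needs C=O over C=C selectivity, which this catalyst class provides by leaving alkenes and allylic alcohols untouched, and it needs racemisation to outrun reduction, which the acidifying aryloxy group at C8, the 0.3 equiv of base and the low hydrogen pressure should ensure.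

**Compound list**
1 | 1-(3,4,5-trimethoxyphenyl)propan-1-one | CCC(=O)c1cc(OC)c(OC)c(OC)c1 | starting material
2 | rac-2-bromo-1-(3,4,5-trimethoxyphenyl)propan-1-one | CC(Br)C(=O)c1cc(OC)c(OC)c(OC)c1 | intermediate
3 | (E)-sinapyl alcohol, 4-[(1E)-3-hydroxyprop-1-en-1-yl]-2,6-dimethoxyphenol | COc1cc(/C=C/CO)cc(OC)c1O | starting material
4 | potassium 4-[(1E)-3-hydroxyprop-1-en-1-yl]-2,6-dimethoxyphenoxide | COc1cc(/C=C/CO)cc(OC)c1[O-].[K+] | intermediate
5 | rac-2-{4-[(1E)-3-hydroxyprop-1-en-1-yl]-2,6-dimethoxyphenoxy}-1-(3,4,5-trimethoxyphenyl)propan-1-one | COc1cc(C(=O)C(C)Oc2c(OC)cc(/C=C/CO)cc2OC)cc(OC)c1OC | intermediate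
6 | potassium enolate of 5 (C8 planar, enolate geometry not defined) | COc1cc(C([O-])=C(C)Oc2c(OC)cc(/C=C/CO)cc2OC)cc(OC)c1OC.[K+] | intermediate
7 | (1R,2R)-2-{4-[(1E)-3-hydroxyprop-1-en-1-yl]-2,6-dimethoxyphenoxy}-1-(3,4,5-trimethoxyphenyl)propan-1-ol (threo; 7R,8R) | COc1cc([C@@H](O)[C@@H](C)Oc2c(OC)cc(/C=C/CO)cc2OC)cc(OC)c1OC | target

Total step count: 3. Longest linear sequence: 3 steps (1 → 2 → 5 → 7).

**Steps most likely to fail**

Step 3. Racemisation at C8 may not outrun reduction, or the catalyst-matched ketone enantiomer may react through a non-Felkin arrangement, so that threo/erythro control erodes. Slow reversible dehydrogenation of the allylic alcohol is a further risk. The fallback would split stereocontrol into substrate control and separation. It sets out from 5: non-chelating Felkin–Anh reduction (NaBH4, 15-crown-5, i-PrOH–CH2Cl2, 0 °C; the crown ether prevents a sodium chelate between the C7 carbonyl and O4') should give racemic threo alcohol rac-(1R*,2R*)-2-{4-[(1E)-3-hydroxyprop-1-en-1-yl]-2,6-dimethoxyphenoxy}-1-(3,4,5-trimethoxyphenyl)propan-1-ol F1. Preparative chromatography on a chiral stationary phase (cellulose tris(3,5-dimethylphenylcarbamate), supercritical CO2–MeOH) would then deliver 7 and set aside its (1S,2S)-enantiomer F2. The fallback comes back to the route at 7.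

Step 2. The hindered phenoxide may act as a base on 2 (dehydrobromination to the aryl vinyl ketone), or the electron-rich monolignol phenoxide may oligomerise oxidatively. The fallback would bring in ring B as a robust, less basic aldehyde and grow the three-carbon chain afterwards. It sets out from 2: alkylation of syringaldehyde F3 (K2CO3, DMF, 50 °C) should give rac-3,5-dimethoxy-4-{[1-oxo-1-(3,4,5-trimethoxyphenyl)propan-2-yl]oxy}benzaldehyde F4. Wittig olefination with (triphenylphosphoranylidene)acetaldehyde (toluene, 80 °C; the stabilised ylide should ignore the ketone) should give rac-(2E)-3-(3,5-dimethoxy-4-{[1-oxo-1-(3,4,5-trimethoxyphenyl)propan-2-yl]oxy}phenyl)prop-2-enal F5. Aldehyde-selective 1,2-reduction with NaBH(OAc)3 (toluene, 80 °C), which spares ketones, should then return the sequence to the route at 5.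

Step 1. Bromination may stray onto C2/C6 of ring A, or C8 may be brominated twice. The fallback would install the leaving group by hypervalent-iodine α-oxygenation instead of halogenation. It sets out from 1: PhI(OH)OTs in MeCN at reflux should give rac-1-oxo-1-(3,4,5-trimethoxyphenyl)propan-2-yl 4-methylbenzenesulfonate F6. F6 would take the place of 2 in the etherification with 3 (K2CO3, acetone, 45 °C) and come back to the route at 5.

**Further compounds**
F1 | step 3 | rac-(1R*,2R*)-2-{4-[(1E)-3-hydroxyprop-1-en-1-yl]-2,6-dimethoxyphenoxy}-1-(3,4,5-trimethoxyphenyl)propan-1-ol (racemic threo alcohol, both enantiomers written) | COc1cc([C@@H](O)[C@@H](C)Oc2c(OC)cc(/C=C/CO)cc2OC)cc(OC)c1OC.COc1cc([C@H](O)[C@H](C)Oc2c(OC)cc(/C=C/CO)cc2OC)cc(OC)c1OC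
F2 | step 3 | (1S,2S)-2-{4-[(1E)-3-hydroxyprop-1-en-1-yl]-2,6-dimethoxyphenoxy}-1-(3,4,5-trimethoxyphenyl)propan-1-ol | COc1cc([C@H](O)[C@H](C)Oc2c(OC)cc(/C=C/CO)cc2OC)cc(OC)c1OC
F3 | step 2 | syringaldehyde, 4-hydroxy-3,5-dimethoxybenzaldehyde | COc1cc(C=O)cc(OC)c1O
F4 | step 2 | rac-3,5-dimethoxy-4-{[1-oxo-1-(3,4,5-trimethoxyphenyl)propan-2-yl]oxy}benzaldehyde | COc1cc(C(=O)C(C)Oc2c(OC)cc(C=O)cc2OC)cc(OC)c1OC
F5 | step 2 | rac-(2E)-3-(3,5-dimethoxy-4-{[1-oxo-1-(3,4,5-trimethoxyphenyl)propan-2-yl]oxy}phenyl)prop-2-enal | COc1cc(C(=O)C(C)Oc2c(OC)cc(/C=C/C=O)cc2OC)cc(OC)c1OC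
F6 | step 1 | rac-1-oxo-1-(3,4,5-trimethoxyphenyl)propan-2-yl 4-methylbenzenesulfonate | CC(OS(=O)(=O)c1ccc(C)cc1)C(=O)c1cc(OC)c(OC)c(OC)c1
A1 | direct plan | 4-bromo-2,6-dimethoxyphenol | COc1cc(Br)cc(OC)c1O
A2 | direct plan | rac-2-bromopropanoic acid | CC(Br)C(=O)O
A3 | direct plan | rac-2-(4-bromo-2,6-dimethoxyphenoxy)propanoic acid | CC(Oc1c(OC)cc(Br)cc1OC)C(=O)O
A4 | direct plan | 3,4,5-trimethoxybenzaldehyde | COc1cc(C=O)cc(OC)c1OC
A5 | direct plan | (1R,2R)-2-(4-bromo-2,6-dimethoxyphenoxy)-1-(3,4,5-trimethoxyphenyl)propan-1-ol | COc1cc([C@@H](O)[C@@H](C)Oc2c(OC)cc(Br)cc2OC)cc(OC)c1OC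
A6 | direct plan | (E)-3-(4,4,5,5-tetramethyl-1,3,2-dioxaborolan-2-yl)prop-2-en-1-ol | OC/C=C/B1OC(C)(C)C(C)(C)O1
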